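(The earlier runs and the new flask come from a simulation with made-up constants; noise was put on by code.)

For whoever took over the bench, I began from the late hours of the cedar run. There, at 6.00 h, I read 22% other capture product and 3% target, each with a scatter of 2 percentage points, while 78% substrate remained.

cedar run (percent of the substrate charged)

| time / h | other capture product / % | target / % | substrate / % |
|---|---|---|---|
| 1.33 | 6 | 0 | 94 |
| 2.50 | 14 | 0 | 86 |
| 4.00 | 16 | 5 | 88 |
| 5.00 | 20 | 1 | 77 |
| 6.00 | 22 | 3 | 78 |

(scatter of a reading: 2 percentage points)

The flask in hand had a different charge of substrate.

| flask | substrate | first nucleophile | second nucleophile | remark | time |
|---|---|---|---|---|---|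
| cedar | 0.45 M | 0.54 M | 0.27 M | run made earlier |  |
| flask | 0.30 M | 0.540 M | 0.270 M |  | 2.5 d |

- share of other capture product in other capture product plus target at 50 min
- share of other capture product in other capture product plus target at 6.0 h
- share of other capture product in other capture product plus target at 2.5 d
- which of other capture product and target there is more of at 2.5 d

- amounts and yields of target count crystals too
- given per volume of solution although it is solid: crystals
- steps thought possible: substrate -> intermediate; first nucleophile + intermediate <-> target; second nucleophile + intermediate -> other capture product; intermediate -> solvolysis product; crystals <-> target

Each unit of other capture product uses one of second nucleophile, so in my balance the other capture product formed plus the second nucleophile left equalled the charge. In this flask second nucleophile was the limiting reagent of that step, so I named the capture ceiling: second nucleophile charged over substrate charged, 90.0% of the substrate charged. The cedar ceiling, 60.0%, stood above its last reading, so those readings had not tested it. I told my successor to expect other capture product in the lead at 2.5 d, below the ceiling. The ceiling is a ratio of two charges, so I asked that no substrate be added.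

The forecast gave shares of 91%, 89% and 81%, with other capture product leading, and said “nothing shows early target later reverting”.

The flask gave 95.7%, 99.1% and 99.9%, with other capture product leading; the last share lay 19 points above the forecast, and the backward turnover of the target step was 99.5% of the forward one.

    substrate → intermediate (k = 7.69 × 10⁻⁴ min⁻¹)
    first nucleophile + intermediate ⇌ target (K = 2.10 M⁻¹, k = 0.0576 M⁻¹ min⁻¹)
    second nucleophile + intermediate → other capture product (k = 1.47 M⁻¹ min⁻¹)
    intermediate → solvolysis product (k = 0.0261 min⁻¹)
    crystals ⇌ target, rate k5*(cs5 - [target]) while solid is left; crystals form when [target] > cs5 (solubility = 7.60 mM, k = 0.0766 min⁻¹)

At 2.50 d the intermediate in this flask went to other capture product 1.6 times as fast as to solvolysis product, and solvolysis had by then turned over 13.2% of the substrate charged. Other capture product stood at 80.4%, below the ceiling of 90.0%, with 11% of the second nucleophile unbound. A neighbouring flask with 1.2 M of substrate had a ceiling of 22.5%, and at 2.50 d it held 22.5% other capture product, with 0% of the charged second nucleophile left.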